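**Plan**

- Labels follow the target: C1 ring ketone, C2 (CH2OH), C3, C4, C5 (quaternary), C6 (enol ester arm), C7 (acetonyl arm), C1′–C5′ side chain. TBS = tert-butyldimethylsilyl, PMB = 4-methoxybenzyl.
- Enabling feature: from the ketone carbon of the C7 acetonyl group through its CH2, C7, C6 and the first arm carbon to the O-bearing vinyl carbon there are six carbons in a row, with C6 and C7 trans. Joining the two end carbons by a C=C bond re-creates a 1-methylcyclohexene, so both arms can be stored in that ring.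
- Retrosynthetic cuts, in order: C3′–OOH (ene); enol ester C–O; the two arm carbonyls back to the cyclohexene C=C; C5–CH3 (1,6-cuprate); C4=C5 (dehydration); C2=C3 (metathesis); C1–C2 (vinyllithium on a lactone); C4–C5 (allyl to ketone); last the C6–CH2 and C7–CH2 bonds of the cyclohexene (Diels–Alder).
- Forward: cyclohexene first, a temporary γ-lactone second, the seven-membered ring third (metathesis). After methyl delivery to C5 the cyclohexene is opened and the side chain, enol ester and hydroperoxide are finished.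
- Stereochemistry: C6/C7 trans from the (E)-dienophile, absolute sense from the chiral oxazaborolidinium. C5 from axial 1,6-delivery of methyl anti to C6–H, which is why the dienophile ketone carries the side-chain carbons and methyl comes last. C3′ forms without control in the final ene reaction and the (3′S)-epimer is separated.

Key step: step 2

Assumption: the (S)-configured catalyst is taken to give (1S,6S)-6; should the sense of induction be the reverse, the (R)-catalyst is used with no other change.

**Step 1**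
Reactants: 1 ethyl (E)-4-chloro-4-oxobut-2-enoate (ethyl fumaroyl chloride); 2 tert-butyl(3-iodopropoxy)dimethylsilane
Product: 4 ethyl (E)-7-(TBS-oxy)-4-oxohept-2-enoate, via alkylzinc iodide 3 (not isolated)
Conditions: 2, Zn dust, LiCl, THF, 40 °C; then 1, Pd(PPh3)4 (cat.), THF, 0 °C → rt
Reagents that add atoms: none
Why: Negishi acylation: zinc inserts into the primary C–I bond, zerovalent palladium adds oxidatively to the acyl chloride and, after transmetallation, reductive elimination gives the ketone, the alkylzinc halide being too unreactive to attack the ester, the product ketone or the enoate π bond, so the (E)-alkene survives.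

**Step 2**
Reactants: 4 ethyl (E)-7-(TBS-oxy)-4-oxohept-2-enoate; 5 isoprene
Product: 6 ethyl (1S,6S)-6-[4-(TBS-oxy)butanoyl]-3-methylcyclohex-3-ene-1-carboxylate (ring C1 = target C7; ring C6 = target C6)
Conditions: (S)-3,3-diphenyl-1-(o-tolyl)tetrahydro-1H,3H-pyrrolo[1,2-c][1,3,2]oxazaborole (20 mol %), Tf2NH (18 mol %), 5 (excess), CH2Cl2, −78 → −40 °C
Reagents that add atoms: none
Why: The protonated oxazaborolidine binds the ketone oxygen of 4, which is more basic than the ester oxygen, so the LUMO is lowered and its largest coefficient lies on the ester-bearing carbon (β to the ketone); isoprene C1, the terminus with the largest HOMO coefficient, bonds there in a concerted, asynchronous, suprafacial [4+2] cycloaddition. The closest known reactions are Lewis-acid-promoted Diels–Alder additions of isoprene to (E)-4-oxo-2-enoates, which give the ketone-directed para adduct, and oxazaborolidinium-catalysed enantioselective Diels–Alder additions of acyclic enones and fumarates to 2-substituted butadienes. The one ring formed, the cyclohexene, closes in a single intermolecular event in which both new σ bonds (target C7 to the acetonyl CH2 and target C6 to the first arm carbon) are made on the same face of each partner. The trans relationship of the two new stereocentres follows from the (E)-geometry of the dienophile because the addition is stereospecific, and their absolute configuration follows from the catalyst, whose aryl group covers one face of the bound s-trans enone. The step needs regioselectivity (ring methyl para to the acyl-bearing carbon) and face selectivity; the first is secured by the basicity difference between the ketone and the ester within 4, the second by the catalyst, and endo/exo orientation creates no stereocentre here.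

**Step 3**
Reactants: 6 ethyl (1S,6S)-6-[4-(TBS-oxy)butanoyl]-3-methylcyclohex-3-ene-1-carboxylate
Product: 8 (3aS,7aS)-3-allyl-3-[3-(TBS-oxy)propyl]-6-methyl-3a,4,7,7a-tetrahydro-2-benzofuran-1(3H)-one (trans-fused C3-epimer mixture), via bromomagnesium alkoxide 7 (not isolated)
Conditions: allylMgBr (1.05 equiv), THF, −78 °C → rt
Reagents that add atoms: allylmagnesium bromide, C=CC[Mg]Br
Why: Chemoselective Grignard addition (at −78 °C the ketone is far more electrophilic than the ester) followed on warming by 5-exo-trig acyl substitution of the ester by the tertiary alkoxide (lactonisation) should give the trans-fused γ-lactone; the new carbinol centre forms without control, which is immaterial because it becomes trigonal in step 7.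

**Step 4**
Reactants: 9 2-bromoprop-2-en-1-ol
Product: 10 1-{[(2-bromoprop-2-en-1-yl)oxy]methyl}-4-methoxybenzene (2-bromoallyl PMB ether)
Conditions: NaH, PMBCl, Bu4NI (cat.), THF, 0 °C → rt
Reagents that add atoms: 4-methoxybenzyl chloride, COc1ccc(CCl)cc1
Why: Williamson ether synthesis: the sodium alkoxide displaces chloride from the benzylic halide under iodide catalysis, and the vinylic bromide is inert to these conditions.

**Step 5**
Reactants: 8 lactone from step 3; 10 2-bromoallyl PMB ether
Product: 12 1-[(1S,6S)-6-(7-(TBS-oxy)-4-hydroxyhept-1-en-4-yl)-3-methylcyclohex-3-en-1-yl]-2-[(PMB-oxy)methyl]prop-2-en-1-one (carbinol epimers), via vinyllithium 11 (not isolated)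
Conditions: 10, t-BuLi (2 equiv), Et2O, −78 °C; then 8, −78 °C; AcOH quench at −78 °C
Reagents that add atoms: none
Why: Bromine–lithium exchange gives the 2-lithioallyl ether, which adds once to the lactone carbonyl because the lithium lactolate is stable at −78 °C (organolithium addition to a lactone), and protonation releases the 2-substituted vinyl ketone and the tertiary alcohol, which may rest as the five-membered lactol.

**Step 6**
Reactants: 12 hydroxy enone from step 5
Product: 13 (4aS,9aS)-9-hydroxy-3-methyl-6-[(PMB-oxy)methyl]-9-[3-(TBS-oxy)propyl]-1,4,4a,8,9,9a-hexahydro-5H-benzo[7]annulen-5-one (C9 epimers; benzannulene C5, C6, C9, C9a, C4a = target C1, C2, C5, C6, C7)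
Conditions: second-generation Hoveyda–Grubbs catalyst (10 mol %), toluene (high dilution), 80 °C
Reagents that add atoms: none
Why: Ring-closing metathesis: the ruthenium carbene formed at the allyl group closes onto the 1,1-disubstituted enone alkene with loss of ethene, as in known routes to 2-substituted cyclohept-2-enones, while the trisubstituted endocyclic alkene and the saturated side chain cannot compete, and no stereocentre is affected.

**Step 7**
Reactants: 13 hydroxy cycloheptenone from step 6
Product: 15 (4aS,9aS)-3-methyl-6-[(PMB-oxy)methyl]-9-[3-(TBS-oxy)propyl]-1,4,4a,9a-tetrahydro-5H-benzo[7]annulen-5-one, via mesylate 14 (not isolated)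
Conditions: MsCl, Et3N, CH2Cl2, −20 → 0 °C; then DBU, rt
Reagents that add atoms: none
Why: Mesylation of the tertiary alcohol through sulfene followed by DBU-induced vinylogous E1cB elimination: the only acidic β-hydrogens are those on C4 (γ to the enone), so the new double bond is placed at C4=C5 in conjugation and C6–H is not touched.

**Step 8**
Reactants: 15 2,4-dienone from step 7
Product: 17 (4aS,9S,9aS)-3,9-dimethyl-6-[(PMB-oxy)methyl]-9-[3-(TBS-oxy)propyl]-1,4,4a,8,9,9a-hexahydro-5H-benzo[7]annulen-5-one, via β,γ-enone 16 (not isolated)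
Conditions: Me2CuLi (from MeLi and CuI), Et2O, −78 → −30 °C; AcOH quench at −78 °C; then DBU (cat.), CH2Cl2, 0 °C
Reagents that add atoms: methyllithium, [Li]C
Why: 1,6-Conjugate addition of a Gilman cuprate to a 2,4-dienone, the reaction type used to place 7α-methyl groups on steroidal 4,6-dien-3-ones: copper transfers methyl to the δ-carbon C5 and, in the trans-fused bicycle whose C6–H is locked axial, methyl should enter axially on the face anti to C6–H, which sets (5S) with methyl cis to the C6 ring methylene; kinetic α-protonation gives the β,γ-enone 16 and catalytic DBU returns the double bond to C2=C3.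

**Step 9**
Reactants: 17 enone from step 8
Product: 18 (4aS,9S,9aS)-2,3-epoxy-3,9-dimethyl-6-[(PMB-oxy)methyl]-9-[3-(TBS-oxy)propyl]-1,2,3,4,4a,8,9,9a-octahydro-5H-benzo[7]annulen-5-one (both epoxide diastereomers)
Conditions: mCPBA, CH2Cl2, 0 °C
Reagents that add atoms: 3-chloroperoxybenzoic acid, OOC(=O)c1cccc(Cl)c1
Why: Prilezhaev epoxidation: the peracid reacts only with the electron-rich trisubstituted cyclohexene alkene, the enone alkene being electron-poor, and both epoxide diastereomers are acceptable because the two epoxide carbons become carbonyl carbons in step 13.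

**Step 10**
Reactants: 18 epoxide from step 9
Product: 19 (4aS,9S,9aS)-2,3-epoxy-9-(3-hydroxypropyl)-3,9-dimethyl-6-[(PMB-oxy)methyl]-1,2,3,4,4a,8,9,9a-octahydro-5H-benzo[7]annulen-5-one
Conditions: TBAF, AcOH, THF, 0 °C → rt
Reagents that add atoms: none
Why: Fluoride-induced cleavage of the primary silyl ether, buffered with acetic acid so that the alkoxide does not touch the enone or the epoxide.

**Step 11**
Reactants: 19 primary alcohol from step 10
Product: 20 3-[(4aS,9S,9aS)-2,3-epoxy-3,9-dimethyl-6-[(PMB-oxy)methyl]-5-oxo-1,2,3,4,4a,8,9,9a-octahydro-5H-benzo[7]annulen-9-yl]propanal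
Conditions: Dess–Martin periodinane, pyridine, CH2Cl2, 0 °C → rt
Reagents that add atoms: none
Why: Dess–Martin oxidation of the primary alcohol to the aldehyde under buffered conditions that leave the epoxide, the enone and the PMB ether untouched.

**Step 12**
Reactants: 20 aldehyde from step 11
Product: 21 (4aS,9S,9aS)-2,3-epoxy-3,9-dimethyl-9-(4-methylpent-3-en-1-yl)-6-[(PMB-oxy)methyl]-1,2,3,4,4a,8,9,9a-octahydro-5H-benzo[7]annulen-5-one
Conditions: i-PrPPh3I, n-BuLi, THF, 0 °C; then 20, −78 → 0 °C
Reagents that add atoms: isopropyltriphenylphosphonium iodide, CC(C)[P+](c1ccccc1)(c1ccccc1)c1ccccc1.[I-]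
Why: Wittig olefination: the non-stabilised isopropylidene ylide reacts at −78 °C with the aldehyde much faster than with the hindered, conjugated ring ketone, and the trisubstituted alkene formed has no geometry to control.

**Step 13**
Reactants: 21 epoxide with the 4-methylpent-3-enyl side chain
Product: 23 (5S,6S,7S)-5-methyl-5-(4-methylpent-3-en-1-yl)-6-(2-oxoethyl)-7-(2-oxopropyl)-2-[(PMB-oxy)methyl]cyclohept-2-en-1-one, via diol 22 (not isolated)
Conditions: H5IO6, THF/H2O, 0 °C
Reagents that add atoms: water, O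
Why: Acid-promoted hydrolysis of the epoxide to the vicinal diol and Malaprade glycol cleavage by periodic acid should release the methyl ketone on the C7 methylene and the aldehyde on the C6 methylene; periodic acid does not attack the alkenes and C6 and C7 are not involved.

**Step 14**
Reactants: 24 3-methylbut-2-enoic acid (two molecules per molecule of product)
Product: 25 3-methylbut-2-enoic anhydride
Conditions: 24 (2 equiv), DCC (1 equiv), CH2Cl2, 0 °C → rt; filtration from the urea
Reagents that add atoms: 3-methylbut-2-enoic acid (the second molecule of 24), CC(C)=CC(=O)O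
Why: Carbodiimide-mediated dehydration: one molecule of the acid adds to DCC to give the O-acylisourea, a second molecule of the acid attacks its acyl carbon, and the symmetrical anhydride forms with loss of the urea; this is chosen over the acid chloride to avoid deconjugation through a vinylketene.

**Step 15**
Reactants: 23 keto aldehyde from step 13; 25 3-methylbut-2-enoic anhydride
Product: 26 (5S,6S,7S)-5-methyl-6-[(E)-2-(3-methylbut-2-enoyloxy)ethenyl]-5-(4-methylpent-3-en-1-yl)-7-(2-oxopropyl)-2-[(PMB-oxy)methyl]cyclohept-2-en-1-one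
Conditions: 25, Et3N, DMAP, THF, 40 °C
Reagents that add atoms: none
Why: O-Acylation of the aldehyde enolate (enol ester formation): triethylamine enolises the aldehyde, the only carbonyl with unhindered and sufficiently acidic α-hydrogens, the acylpyridinium formed from 25 and DMAP traps the enolate on oxygen, and the (E)-enol ester is favoured because it keeps the acyloxy group away from the C6 ring carbon.

**Step 16**
Reactants: 26 PMB-protected enol ester
Product: 27 (5S,6S,7S)-2-(hydroxymethyl)-5-methyl-6-[(E)-2-(3-methylbut-2-enoyloxy)ethenyl]-5-(4-methylpent-3-en-1-yl)-7-(2-oxopropyl)cyclohept-2-en-1-one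
Conditions: DDQ, CH2Cl2/pH 7 buffer, 0 °C
Reagents that add atoms: none
Why: Oxidative cleavage of the PMB ether by DDQ (benzylic hydride abstraction and hydrolysis of the oxocarbenium ion) under buffered conditions that leave the enol ester, the enone and the isolated alkene intact.

**Step 17**
Reactants: 27 allylic alcohol with the 4-methylpent-3-enyl side chain
Product: 28 (5S,6S,7S)-5-[(3S)-3-hydroperoxy-4-methylpent-4-en-1-yl]-2-(hydroxymethyl)-5-methyl-6-[(E)-2-(3-methylbut-2-enoyloxy)ethenyl]-7-(2-oxopropyl)cyclohept-2-en-1-one (CNP0216745.1)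
Conditions: O2, tetraphenylporphyrin (cat.), visible light, CH2Cl2, −20 °C
Reagents that add atoms: dioxygen, O=O
Why: Schenck ene reaction: singlet oxygen attacks only the electron-rich trisubstituted side-chain alkene (the enone, enol ester and senecioate alkenes are deactivated), bonds to C3′ and abstracts a hydrogen from a terminal methyl group to give the isopropenyl hydroperoxide; C3′ is too remote from the ring stereocentres for control, so the (3′S)-epimer is to be separated by preparative HPLC from the (3′R)-epimer and from the tertiary hydroperoxide regioisomer.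

**Compound list**

1 | ethyl (E)-4-chloro-4-oxobut-2-enoate | CCOC(=O)/C=C/C(Cl)=O | starting material
2 | tert-butyl(3-iodopropoxy)dimethylsilane | CC(C)(C)[Si](C)(C)OCCCI | starting material
3 | [3-(TBS-oxy)propyl]zinc iodide | CC(C)(C)[Si](C)(C)OCCC[Zn]I | intermediate
4 | ethyl (E)-7-(TBS-oxy)-4-oxohept-2-enoate | CCOC(=O)/C=C/C(=O)CCCO[Si](C)(C)C(C)(C)C | intermediate
5 | isoprene | C=CC(C)=C | starting material
6 | ethyl (1S,6S)-6-[4-(TBS-oxy)butanoyl]-3-methylcyclohex-3-ene-1-carboxylate | CCOC(=O)[C@H]1CC(C)=CC[C@@H]1C(=O)CCCO[Si](C)(C)C(C)(C)C | intermediate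
7 | bromomagnesium alkoxide of the allyl adduct of 6 (carbinol epimers) | CCOC(=O)[C@H]1CC(C)=CC[C@@H]1C(CC=C)(CCCO[Si](C)(C)C(C)(C)C)O[Mg]Br | intermediate
8 | (3aS,7aS)-3-allyl-3-[3-(TBS-oxy)propyl]-6-methyl-3a,4,7,7a-tetrahydro-2-benzofuran-1(3H)-one (C3 epimers) | O=C1OC(CC=C)(CCCO[Si](C)(C)C(C)(C)C)[C@H]2CC=C(C)C[C@H]12 | intermediate
9 | 2-bromoprop-2-en-1-ol | C=C(Br)CO | starting material
10 | 1-{[(2-bromoprop-2-en-1-yl)oxy]methyl}-4-methoxybenzene | C=C(Br)COCc1ccc(OC)cc1 | intermediate
11 | {3-[(4-methoxybenzyl)oxy]prop-1-en-2-yl}lithium | [Li]C(=C)COCc1ccc(OC)cc1 | intermediate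
12 | 1-[(1S,6S)-6-(7-(TBS-oxy)-4-hydroxyhept-1-en-4-yl)-3-methylcyclohex-3-en-1-yl]-2-[(PMB-oxy)methyl]prop-2-en-1-one (carbinol epimers) | C=C(COCc1ccc(OC)cc1)C(=O)[C@H]1CC(C)=CC[C@@H]1C(O)(CC=C)CCCO[Si](C)(C)C(C)(C)C | intermediate
13 | (4aS,9aS)-9-hydroxy-3-methyl-6-[(PMB-oxy)methyl]-9-[3-(TBS-oxy)propyl]-1,4,4a,8,9,9a-hexahydro-5H-benzo[7]annulen-5-one (C9 epimers) | O=C1C(COCc3ccc(OC)cc3)=CCC(O)(CCCO[Si](C)(C)C(C)(C)C)[C@H]2CC=C(C)C[C@H]12 | intermediate
14 | C9 methanesulfonate of 13 | O=C1C(COCc3ccc(OC)cc3)=CCC(OS(C)(=O)=O)(CCCO[Si](C)(C)C(C)(C)C)[C@H]2CC=C(C)C[C@H]12 | intermediate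
15 | (4aS,9aS)-3-methyl-6-[(PMB-oxy)methyl]-9-[3-(TBS-oxy)propyl]-1,4,4a,9a-tetrahydro-5H-benzo[7]annulen-5-one | O=C1C(COCc3ccc(OC)cc3)=CC=C(CCCO[Si](C)(C)C(C)(C)C)[C@H]2CC=C(C)C[C@H]12 | intermediate
16 | (4aS,9S,9aS)-3,9-dimethyl-6-[(PMB-oxy)methyl]-9-[3-(TBS-oxy)propyl]-1,4,4a,6,9,9a-hexahydro-5H-benzo[7]annulen-5-one (C6 epimers) | O=C1C(COCc3ccc(OC)cc3)C=C[C@](C)(CCCO[Si](C)(C)C(C)(C)C)[C@H]2CC=C(C)C[C@H]12 | intermediate
17 | (4aS,9S,9aS)-3,9-dimethyl-6-[(PMB-oxy)methyl]-9-[3-(TBS-oxy)propyl]-1,4,4a,8,9,9a-hexahydro-5H-benzo[7]annulen-5-one | O=C1C(COCc3ccc(OC)cc3)=CC[C@](C)(CCCO[Si](C)(C)C(C)(C)C)[C@H]2CC=C(C)C[C@H]12 | intermediate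
18 | 2,3-epoxide of 17 (both epoxide diastereomers) | O=C1C(COCc3ccc(OC)cc3)=CC[C@](C)(CCCO[Si](C)(C)C(C)(C)C)[C@H]2CC4OC4(C)C[C@H]12 | intermediate
19 | 2,3-epoxide with 9-(3-hydroxypropyl) | O=C1C(COCc3ccc(OC)cc3)=CC[C@](C)(CCCO)[C@H]2CC4OC4(C)C[C@H]12 | intermediate
20 | 2,3-epoxide with 9-(3-oxopropyl) | O=C1C(COCc3ccc(OC)cc3)=CC[C@](C)(CCC=O)[C@H]2CC4OC4(C)C[C@H]12 | intermediate
21 | 2,3-epoxide with 9-(4-methylpent-3-en-1-yl) | O=C1C(COCc3ccc(OC)cc3)=CC[C@](C)(CCC=C(C)C)[C@H]2CC4OC4(C)C[C@H]12 | intermediate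
22 | 2,3-diol from 21 | O=C1C(COCc3ccc(OC)cc3)=CC[C@](C)(CCC=C(C)C)[C@H]2CC(O)C(C)(O)C[C@H]12 | intermediate
23 | (5S,6S,7S)-5-methyl-5-(4-methylpent-3-en-1-yl)-6-(2-oxoethyl)-7-(2-oxopropyl)-2-[(PMB-oxy)methyl]cyclohept-2-en-1-one | CC(C)=CCC[C@@]1(C)CC=C(COCc2ccc(OC)cc2)C(=O)[C@@H](CC(C)=O)[C@@H]1CC=O | intermediate
24 | 3-methylbut-2-enoic acid | CC(C)=CC(=O)O | starting material
25 | 3-methylbut-2-enoic anhydride | CC(C)=CC(=O)OC(=O)C=C(C)C | intermediate
26 | (5S,6S,7S)-5-methyl-6-[(E)-2-(3-methylbut-2-enoyloxy)ethenyl]-5-(4-methylpent-3-en-1-yl)-7-(2-oxopropyl)-2-[(PMB-oxy)methyl]cyclohept-2-en-1-one | CC(C)=CCC[C@@]1(C)CC=C(COCc2ccc(OC)cc2)C(=O)[C@@H](CC(C)=O)[C@@H]1/C=C/OC(=O)C=C(C)C | intermediate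
27 | (5S,6S,7S)-2-(hydroxymethyl)-5-methyl-6-[(E)-2-(3-methylbut-2-enoyloxy)ethenyl]-5-(4-methylpent-3-en-1-yl)-7-(2-oxopropyl)cyclohept-2-en-1-one | CC(C)=CCC[C@@]1(C)CC=C(CO)C(=O)[C@@H](CC(C)=O)[C@@H]1/C=C/OC(=O)C=C(C)C | intermediate
28 | (5S,6S,7S)-5-[(3S)-3-hydroperoxy-4-methylpent-4-en-1-yl]-2-(hydroxymethyl)-5-methyl-6-[(E)-2-(3-methylbut-2-enoyloxy)ethenyl]-7-(2-oxopropyl)cyclohept-2-en-1-one (CNP0216745.1) | C=C(C)[C@H](CC[C@@]1(C)CC=C(CO)C(=O)[C@@H](CC(C)=O)[C@@H]1/C=C/OC(=O)C=C(C)C)OO | target

**Step count and risks**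

Total step count: 17. Longest linear sequence: 15 steps (steps 1–3, 5–13, 15–17).

Steps most likely to fail:

1. Step 8. Methyl may be delivered to the face of C5 syn to C6–H, copper may transfer methyl to C3 (1,4-addition), or the dienolate may expel the PMB-oxy group. The fallback exchanges the roles of the two C5 substituents, so that a preference for the face syn to C6–H becomes productive. It sets out from isoprene 5, which under the conditions of step 2 is combined with commercial methyl (E)-4-oxopent-2-enoate F1 to give methyl (1S,6S)-6-acetyl-3-methylcyclohex-3-ene-1-carboxylate F2. Allylmagnesium bromide gives the bromomagnesium alkoxide F3, which lactonises to (3aS,7aS)-3-allyl-3,6-dimethyl-3a,4,7,7a-tetrahydro-2-benzofuran-1(3H)-one F4. Opening with 11 gives the hydroxy enone F5, and ring-closing metathesis gives the hydroxy cycloheptenone F6. Mesylation gives the tertiary mesylate F7, and DBU elimination gives the 9-methyl dienone F8. A dialkylcuprate made from iodide 2 (t-BuLi, then CuI) then transfers the 3-(TBS-oxy)propyl group to C5 of F8. Protonation gives 16 and conjugation as in step 8 brings the route back at 17.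

2. Step 17. Singlet oxygen cannot discriminate the faces of the remote alkene and can also abstract hydrogen from C2′ to give the tertiary hydroperoxide, and the C3′ epimers may prove hard to separate. The fallback makes the C3′–O bond under reagent control and introduces the O–O unit by substitution. It sets out from 26: photooxygenation as in step 17 gives the C3′-epimeric hydroperoxides F9, which are reduced in the same flask with PPh3 to the epimeric allylic alcohols F10; the tertiary alcohol regioisomer is removed by chromatography. Sharpless kinetic resolution (Ti(OiPr)4, L-(+)-diisopropyl tartrate, t-BuOOH, CH2Cl2, −20 °C) should consume the (3′S)-epimer as the epoxy alcohol F11 and leave the (3′R)-alcohol F12. Mesylation (MsCl, Et3N, −40 °C) gives the (3′R)-mesylate F13. Displacement with anhydrous H2O2 in Et2O at low temperature, with inversion, would give the (3′S)-hydroperoxide PMB ether F14. DDQ as in step 16 brings the route back at 28. The weak point of this fallback is the displacement, which must outrun ionisation of the allylic mesylate.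

3. Step 6. Ring closure onto the electron-poor 1,1-disubstituted alkene may be slow, giving way to intermolecular metathesis and catalyst decay. The fallback closes the ring at the allylic alcohol oxidation level. It sets out from 12: Luche reduction (NaBH4, CeCl3·7H2O, MeOH, −78 °C) gives the allylic diol F15, whose more electron-rich 1,1-disubstituted alkene should close readily with the second-generation Grubbs catalyst to the cycloheptene diol F16. Oxidation of the secondary allylic alcohol with MnO2 brings the route back at 13.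

**Further compounds**

F1 | step 8 | methyl (E)-4-oxopent-2-enoate | CC(=O)/C=C/C(=O)OC
F2 | step 8 | methyl (1S,6S)-6-acetyl-3-methylcyclohex-3-ene-1-carboxylate | COC(=O)[C@H]1CC(C)=CC[C@@H]1C(C)=O
F3 | step 8 | bromomagnesium alkoxide of the allyl adduct of F2 (carbinol epimers) | COC(=O)[C@H]1CC(C)=CC[C@@H]1C(C)(CC=C)O[Mg]Br
F4 | step 8 | (3aS,7aS)-3-allyl-3,6-dimethyl-3a,4,7,7a-tetrahydro-2-benzofuran-1(3H)-one (C3 epimers) | O=C1OC(C)(CC=C)[C@H]2CC=C(C)C[C@H]12
F5 | step 8 | 1-[(1S,6S)-6-(2-hydroxypent-4-en-2-yl)-3-methylcyclohex-3-en-1-yl]-2-[(PMB-oxy)methyl]prop-2-en-1-one (carbinol epimers) | C=C(COCc1ccc(OC)cc1)C(=O)[C@H]1CC(C)=CC[C@@H]1C(C)(O)CC=C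
F6 | step 8 | (4aS,9aS)-9-hydroxy-3,9-dimethyl-6-[(PMB-oxy)methyl]-1,4,4a,8,9,9a-hexahydro-5H-benzo[7]annulen-5-one (C9 epimers) | O=C1C(COCc3ccc(OC)cc3)=CCC(C)(O)[C@H]2CC=C(C)C[C@H]12
F7 | step 8 | C9 methanesulfonate of F6 | O=C1C(COCc3ccc(OC)cc3)=CCC(C)(OS(C)(=O)=O)[C@H]2CC=C(C)C[C@H]12
F8 | step 8 | (4aS,9aS)-3,9-dimethyl-6-[(PMB-oxy)methyl]-1,4,4a,9a-tetrahydro-5H-benzo[7]annulen-5-one | O=C1C(COCc3ccc(OC)cc3)=CC=C(C)[C@H]2CC=C(C)C[C@H]12
F9 | step 17 | C3′-epimeric hydroperoxides of 26 (3-hydroperoxy-4-methylpent-4-enyl side chain) | C=C(C)C(CC[C@@]1(C)CC=C(COCc2ccc(OC)cc2)C(=O)[C@@H](CC(C)=O)[C@@H]1/C=C/OC(=O)C=C(C)C)OO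
F10 | step 17 | C3′-epimeric allylic alcohols (3-hydroxy-4-methylpent-4-enyl side chain) | C=C(C)C(CC[C@@]1(C)CC=C(COCc2ccc(OC)cc2)C(=O)[C@@H](CC(C)=O)[C@@H]1/C=C/OC(=O)C=C(C)C)O
F11 | step 17 | epoxy alcohol from the (3′S)-alcohol (4,5-epoxy-3-hydroxy-4-methylpentyl side chain) | CC3(CO3)[C@H](CC[C@@]1(C)CC=C(COCc2ccc(OC)cc2)C(=O)[C@@H](CC(C)=O)[C@@H]1/C=C/OC(=O)C=C(C)C)O
F12 | step 17 | (3′R)-allylic alcohol | C=C(C)[C@@H](CC[C@@]1(C)CC=C(COCc2ccc(OC)cc2)C(=O)[C@@H](CC(C)=O)[C@@H]1/C=C/OC(=O)C=C(C)C)O
F13 | step 17 | (3′R)-methanesulfonate | C=C(C)[C@@H](CC[C@@]1(C)CC=C(COCc2ccc(OC)cc2)C(=O)[C@@H](CC(C)=O)[C@@H]1/C=C/OC(=O)C=C(C)C)OS(C)(=O)=O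
F14 | step 17 | (3′S)-hydroperoxide PMB ether | C=C(C)[C@H](CC[C@@]1(C)CC=C(COCc2ccc(OC)cc2)C(=O)[C@@H](CC(C)=O)[C@@H]1/C=C/OC(=O)C=C(C)C)OO
F15 | step 6 | 1-[(1S,6S)-6-(7-(TBS-oxy)-4-hydroxyhept-1-en-4-yl)-3-methylcyclohex-3-en-1-yl]-2-[(PMB-oxy)methyl]prop-2-en-1-ol (epimers at both carbinols) | C=C(COCc1ccc(OC)cc1)C(O)[C@H]1CC(C)=CC[C@@H]1C(O)(CC=C)CCCO[Si](C)(C)C(C)(C)C
F16 | step 6 | (4aS,9aS)-3-methyl-6-[(PMB-oxy)methyl]-9-[3-(TBS-oxy)propyl]-4,4a,5,8,9,9a-hexahydro-1H-benzo[7]annulene-5,9-diol (C5 and C9 epimers) | OC1C(COCc3ccc(OC)cc3)=CCC(O)(CCCO[Si](C)(C)C(C)(C)C)[C@H]2CC=C(C)C[C@H]12
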